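**Strategy.** The six-membered quinone carbocycle is traced back to a benzene ring whose C2–C3 bond (quinone numbering: C1=O, C2–OH, C3–side chain, C4=O, C5–OMe) is made by an intramolecular aldol condensation. The step exploits the fact that ring carbon C3 and its CH2–CH(O)–C13H27 chain are the acyl carbon and tail of (R)-3-hydroxyhexadecanoic acid. In one operation, amine-mediated cyclisation–dehydration closes the arene and leaves one free phenol, the future C5 methoxyl. The precursor is a 2,2-dimethyl-1,3-dioxin-4-one carrying a 2,4-dioxoalkyl chain, with the silyl-protected (R)-carbinol β to the distal ketone.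

Key step: step 7

Remark: diketone 11 is drawn in its keto form although it should exist largely as enol tautomers, and acetyl chloride is taken as a fourth commercial building block because the keto-dioxinone needs a two-carbon acyl unit.

**Route**

Step 1
Reactants: 1 tetradecanoyl chloride, 2 Meldrum's acid (2,2-dimethyl-1,3-dioxane-4,6-dione)
Product: 4 methyl 3-oxohexadecanoate, via acyl Meldrum's acid 3 (not isolated)
Conditions: pyridine, CH2Cl2, 0 °C to rt; then MeOH, reflux
Reagents that add atoms: methanol, CO
Why: Pyridine-mediated C-acylation of Meldrum's acid gives the enolised acyl derivative 3, which in refluxing methanol fragments through an acyl ketene with loss of acetone and CO2 to the β-keto ester (acylation–alcoholysis–decarboxylation sequence).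

Step 2
Reactants: 4 methyl 3-oxohexadecanoate
Product: 5 methyl (R)-3-hydroxyhexadecanoate
Conditions: H2 (50 bar), RuCl2[(R)-BINAP] (0.2 mol%), MeOH, 50 °C
Reagents that add atoms: none
Why: Noyori asymmetric hydrogenation, in which the keto ester chelates divalent ruthenium through both carbonyls and the (R)-BINAP ligand directs hydride to the ketone face that gives the (R)-carbinol, as is general for simple 3-oxoalkanoates; this sets the only stereocentre of the target.

Step 3
Reactants: 5 methyl (R)-3-hydroxyhexadecanoate
Product: 6 methyl (R)-3-(tert-butyldimethylsilyloxy)hexadecanoate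
Conditions: TBSCl, imidazole, DMF, rt
Reagents that add atoms: tert-butyldimethylsilyl chloride, CC(C)(C)[Si](C)(C)Cl
Why: Imidazole-promoted silylation of a secondary alcohol (silyl ether formation) takes place at oxygen only, so the stereocentre is untouched.

Step 4
Reactants: 6 methyl (R)-3-(tert-butyldimethylsilyloxy)hexadecanoate
Product: 7 (R)-3-(tert-butyldimethylsilyloxy)-N-methoxy-N-methylhexadecanamide
Conditions: MeNH(OMe)·HCl, iPrMgCl, THF, −20 to 0 °C
Reagents that add atoms: N,O-dimethylhydroxylamine hydrochloride, CNOC.Cl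
Why: Aminolysis of the methyl ester by the chloromagnesium amide of N,O-dimethylhydroxylamine (Weinreb amide formation) proceeds at or below 0 °C, where this weakly basic amide should not trigger β-elimination of the silyloxy group.

Step 5
Reactants: 8 2,2,6-trimethyl-4H-1,3-dioxin-4-one, 9 acetyl chloride
Product: 10 2,2-dimethyl-6-(2-oxopropyl)-4H-1,3-dioxin-4-one
Conditions: LiN(SiMe3)2, THF, −78 °C; then 9 (0.5 equiv relative to the dienolate), −78 °C; sat. aq. NH4Cl
Reagents that add atoms: none
Why: Deprotonation of the 6-methyl group gives the lithium dienolate, which is C-acylated at its γ-carbon by the acid chloride (Claisen-type acylation), the excess dienolate absorbing the acidity of the keto-dioxinone formed.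

Step 6
Reactants: 10 2,2-dimethyl-6-(2-oxopropyl)-4H-1,3-dioxin-4-one, 7 (R)-3-(tert-butyldimethylsilyloxy)-N-methoxy-N-methylhexadecanamide
Product: 11 6-[(R)-6-(tert-butyldimethylsilyloxy)-2,4-dioxononadecyl]-2,2-dimethyl-4H-1,3-dioxin-4-one
Conditions: LiN(iPr)2 (2.1 equiv per 10, dianion in excess), THF, −78 °C; then 7, −78 to −20 °C; sat. aq. NH4Cl
Reagents that add atoms: none
Why: The dianion of the keto-dioxinone reacts at its more basic terminal carbanion (the former methyl group) in a crossed Claisen condensation, and the Weinreb amide holds the adduct as a chelated tetrahedral intermediate, so the 1,3-diketone is released only on work-up and cannot be attacked twice.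

Step 7
Reactants: 11 6-[(R)-6-(tert-butyldimethylsilyloxy)-2,4-dioxononadecyl]-2,2-dimethyl-4H-1,3-dioxin-4-one
Product: 13 5-[(R)-2-(tert-butyldimethylsilyloxy)pentadecyl]-7-hydroxy-2,2-dimethyl-4H-benzo[d][1,3]dioxin-4-one, via cyclic aldol carbinol 12 (not isolated)
Conditions: Et3N (5 equiv), CH2Cl2, rt
Reagents that add atoms: none
Why: Triethylamine enolises the methylene flanked by the dioxinone and the C2 ketone, the vinylogous enolate attacks through dioxinone C5 onto the C4 ketone, and carbinol 12 then loses water while the C2 ketone enolises to the phenol (intramolecular aldol condensation–aromatisation). The closest known reaction type is the base-mediated aromatisation of 6-(2,4-dioxoalkyl)dioxinones to acetonide-protected resorcylates, the laboratory analogue of polyketide cyclisation. The one ring closed is the benzene ring, formed in a 6-(enolexo)-exo-trig mode. No stereocentre is created, and the (R)-silyloxy carbon lies β, not α, to a carbonyl, so it cannot epimerise by enolisation. The step needs C–C closure in place of attack by an enol oxygen, which is secured because at room temperature the dioxinone keeps the carboxyl terminus masked (no acyl ketene, hence no pyranone). It also needs to avoid E1cB loss of the silyloxy group, which is secured by the weak amine base, the poor leaving ability of a silanolate and the consumption of the C4 ketone by the ring closure.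

Step 8
Reactants: 13 5-[(R)-2-(tert-butyldimethylsilyloxy)pentadecyl]-7-hydroxy-2,2-dimethyl-4H-benzo[d][1,3]dioxin-4-one
Product: 14 5-[(R)-2-(tert-butyldimethylsilyloxy)pentadecyl]-7-methoxy-2,2-dimethyl-4H-benzo[d][1,3]dioxin-4-one
Conditions: MeI, K2CO3, acetone, reflux
Reagents that add atoms: iodomethane, CI
Why: Williamson ether synthesis on the only free phenol, the second phenolic oxygen being locked in the acetonide, so the methyl group can only go to the oxygen that becomes the C5 methoxyl.

Step 9
Reactants: 14 5-[(R)-2-(tert-butyldimethylsilyloxy)pentadecyl]-7-methoxy-2,2-dimethyl-4H-benzo[d][1,3]dioxin-4-one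
Product: 17 3-[(R)-2-hydroxypentadecyl]-5-methoxyphenol, via salicylic acid 15 (not isolated), via silyl ether phenol 16 (not isolated)
Conditions: KOH (aq., excess), 1,4-dioxane, 110 °C (sealed tube); then conc. HCl to pH 1, MeOH, rt
Reagents that add atoms: none
Why: Hydroxide opens the activated aryl acylal (saponification) to salicylate 15, which as a 2,4-dioxygenated benzoic acid should undergo protodecarboxylation by ipso-protonation on heating, and acidic methanolysis then cleaves the silyl ether at the Si–O bond, leaving the configuration of the non-benzylic carbinol intact.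

Step 10
Reactants: 17 3-[(R)-2-hydroxypentadecyl]-5-methoxyphenol
Product: 18 2-[(R)-2-hydroxypentadecyl]-6-methoxy-1,4-benzoquinone
Conditions: (KSO3)2NO (2.5 equiv), aq. KH2PO4, acetone, rt
Reagents that add atoms: potassium nitrosodisulfonate (Fremy's salt), [K+].[K+].[O]N(S(=O)(=O)[O-])S(=O)(=O)[O-]
Why: Teuber oxidation, in which one nitroxyl radical abstracts the phenolic hydrogen and a second delivers oxygen to the free para carbon (between the methoxyl and the alkyl group), converts phenols of this type into para-quinones and tolerates a free secondary alcohol.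

Step 11
Reactants: 18 2-[(R)-2-hydroxypentadecyl]-6-methoxy-1,4-benzoquinone
Product: 19 3-[(R)-2-acetoxypentadecyl]-5-methoxybenzene-1,2,4-triyl triacetate
Conditions: Ac2O, conc. H2SO4 (cat.), 0 °C to rt
Reagents that add atoms: acetic anhydride, CC(=O)OC(C)=O
Why: Thiele–Winter acetoxylation, in which the enone on the methoxyl side is deactivated as a vinylogous ester so that acetate adds to the ring CH para to the methoxyl (next to the alkyl group), after which the resulting hydroquinone and the secondary alcohol are acetylated under the same acidic conditions with retention at the carbinol.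

Step 12
Reactants: 19 3-[(R)-2-acetoxypentadecyl]-5-methoxybenzene-1,2,4-triyl triacetate
Product: 21 (R)-1-(2-hydroxy-5-methoxy-3,6-dioxocyclohexa-1,4-dien-1-yl)pentadecan-2-yl acetate, via trihydroxyarene acetate 20 (not isolated)
Conditions: K2CO3, MeOH (degassed), 0 °C, 20 min; then air, 0 °C; 1 M HCl work-up
Reagents that add atoms: none
Why: Aryl acetates undergo base-catalysed methanolysis far faster than a secondary alkyl acetate because phenoxide is the better leaving group, and the liberated 1,2,4-trihydroxyarene 20 should be autoxidised by air to the hydroxy-para-quinone (chemoselective transesterification followed by hydroquinone autoxidation).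

**Compound list**

1 | tetradecanoyl chloride | CCCCCCCCCCCCCC(Cl)=O | starting material
2 | Meldrum's acid (2,2-dimethyl-1,3-dioxane-4,6-dione) | CC1(C)OC(=O)CC(=O)O1 | starting material
3 | 5-(1-hydroxytetradecylidene)-2,2-dimethyl-1,3-dioxane-4,6-dione (acyl Meldrum's acid) | CCCCCCCCCCCCCC(O)=C1C(=O)OC(C)(C)OC1=O | intermediate
4 | methyl 3-oxohexadecanoate | CCCCCCCCCCCCCC(=O)CC(=O)OC | intermediate
5 | methyl (R)-3-hydroxyhexadecanoate | CCCCCCCCCCCCC[C@H](CC(=O)OC)O | intermediate
6 | methyl (R)-3-(tert-butyldimethylsilyloxy)hexadecanoate | CCCCCCCCCCCCC[C@H](CC(=O)OC)O[Si](C)(C)C(C)(C)C | intermediate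
7 | (R)-3-(tert-butyldimethylsilyloxy)-N-methoxy-N-methylhexadecanamide | CCCCCCCCCCCCC[C@H](CC(=O)N(C)OC)O[Si](C)(C)C(C)(C)C | intermediate
8 | 2,2,6-trimethyl-4H-1,3-dioxin-4-one | CC1=CC(=O)OC(C)(C)O1 | starting material
9 | acetyl chloride | CC(Cl)=O | starting material
10 | 2,2-dimethyl-6-(2-oxopropyl)-4H-1,3-dioxin-4-one | CC(=O)CC1=CC(=O)OC(C)(C)O1 | intermediate
11 | 6-[(R)-6-(tert-butyldimethylsilyloxy)-2,4-dioxononadecyl]-2,2-dimethyl-4H-1,3-dioxin-4-one | CCCCCCCCCCCCC[C@H](CC(=O)CC(=O)CC1=CC(=O)OC(C)(C)O1)O[Si](C)(C)C(C)(C)C | intermediate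
12 | 5-[(R)-2-(tert-butyldimethylsilyloxy)pentadecyl]-5-hydroxy-2,2-dimethyl-5,6-dihydro-4H-benzo[d][1,3]dioxine-4,7(8H)-dione (both epimers at the ring carbinol carbon) | CCCCCCCCCCCCC[C@H](CC1(O)CC(=O)CC2=C1C(=O)OC(C)(C)O2)O[Si](C)(C)C(C)(C)C | intermediate
13 | 5-[(R)-2-(tert-butyldimethylsilyloxy)pentadecyl]-7-hydroxy-2,2-dimethyl-4H-benzo[d][1,3]dioxin-4-one | CCCCCCCCCCCCC[C@H](Cc1cc(O)cc2OC(C)(C)OC(=O)c12)O[Si](C)(C)C(C)(C)C | intermediate
14 | 5-[(R)-2-(tert-butyldimethylsilyloxy)pentadecyl]-7-methoxy-2,2-dimethyl-4H-benzo[d][1,3]dioxin-4-one | CCCCCCCCCCCCC[C@H](Cc1cc(OC)cc2OC(C)(C)OC(=O)c12)O[Si](C)(C)C(C)(C)C | intermediate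
15 | 2-hydroxy-4-methoxy-6-[(R)-2-(tert-butyldimethylsilyloxy)pentadecyl]benzoic acid | CCCCCCCCCCCCC[C@H](Cc1cc(OC)cc(O)c1C(O)=O)O[Si](C)(C)C(C)(C)C | intermediate
16 | 3-[(R)-2-(tert-butyldimethylsilyloxy)pentadecyl]-5-methoxyphenol | CCCCCCCCCCCCC[C@H](Cc1cc(O)cc(OC)c1)O[Si](C)(C)C(C)(C)C | intermediate
17 | 3-[(R)-2-hydroxypentadecyl]-5-methoxyphenol | CCCCCCCCCCCCC[C@H](Cc1cc(O)cc(OC)c1)O | intermediate
18 | 2-[(R)-2-hydroxypentadecyl]-6-methoxy-1,4-benzoquinone | CCCCCCCCCCCCC[C@H](CC1=CC(=O)C=C(OC)C1=O)O | intermediate
19 | 3-[(R)-2-acetoxypentadecyl]-5-methoxybenzene-1,2,4-triyl triacetate | CCCCCCCCCCCCC[C@H](Cc1c(OC(C)=O)c(OC(C)=O)cc(OC)c1OC(C)=O)OC(C)=O | intermediate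
20 | (R)-1-(2,3,6-trihydroxy-5-methoxyphenyl)pentadecan-2-yl acetate | CCCCCCCCCCCCC[C@H](Cc1c(O)c(O)cc(OC)c1O)OC(C)=O | intermediate
21 | (R)-1-(2-hydroxy-5-methoxy-3,6-dioxocyclohexa-1,4-dien-1-yl)pentadecan-2-yl acetate (2-hydroxy-5-methoxy-3-[(R)-2-acetoxypentadecyl]-1,4-benzoquinone) | CCCCCCCCCCCCC[C@H](CC1=C(O)C(=O)C=C(OC)C1=O)OC(C)=O | target

**Step count and risk**

Total step count: 12 steps. Longest linear sequence: 11 steps (steps 1–4 and 6–12, from tetradecanoyl chloride); step 5 is a one-step side branch.

Steps most likely to fail: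

1. Step 7 (key step). The closure may be diverted by β-elimination of the silyloxy group from the enolised C4 ketone, by attack of an enol oxygen in place of carbon, or by stalling at the carbinol stage before dehydration. The fallback sets out from 11 and forms the same ring bond from an open-chain ester instead of the intact dioxinone. Heating 11 with excess methanol in toluene at 110 °C should expel acetone and trap the acyl ketene as methyl (R)-9-(tert-butyldimethylsilyloxy)-3,5,7-trioxodocosanoate F1. Cs2CO3 in MeOH at rt should then cyclise and aromatise F1 (ester α-carbon onto the C7 ketone) to methyl 2,4-dihydroxy-6-[(R)-2-(tert-butyldimethylsilyloxy)pentadecyl]benzoate F2. Methylation of the non-chelated 4-hydroxyl (MeI, 1 equiv, K2CO3, acetone) should give methyl 2-hydroxy-4-methoxy-6-[(R)-2-(tert-butyldimethylsilyloxy)pentadecyl]benzoate F3. Hydrolysis of this hindered ester (KOH, aqueous DMSO, 120 °C; then HCl, MeOH) passes through the same acid 15 and comes back to the route at 17.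

2. Step 6. Proton transfer from the α-methylene of the Weinreb amide to the strongly basic dianion may be followed by loss of silanolate, or the acylation may stop short because the amide is a sluggish electrophile. The fallback sets out from 6 and 10 and replaces the Claisen condensation by an aldol addition and an oxidation. Reduction of 6 (iBu2AlH, CH2Cl2, −78 °C) should give (R)-3-(tert-butyldimethylsilyloxy)hexadecanal F4. Addition of F4 to the dianion of 10 (LiN(iPr)2, THF, −78 °C) should give 6-[(6R)-6-(tert-butyldimethylsilyloxy)-4-hydroxy-2-oxononadecyl]-2,2-dimethyl-4H-1,3-dioxin-4-one F5 as a mixture of carbinol epimers. Oxidation with Dess–Martin periodinane (NaHCO3, CH2Cl2) removes the new carbinol stereocentre and comes back to the route at 11.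

3. Step 12. Chemoselectivity between aryl and alkyl acetate solvolysis may be lost, or the electron-rich triol may be degraded under basic aerobic conditions. The fallback sets out from 19 and gives up the differentiation at this stage. Exhaustive methanolysis (NaOMe, MeOH, then air and acidification) should give 2-hydroxy-3-[(R)-2-hydroxypentadecyl]-5-methoxy-1,4-benzoquinone F6. Acetylation of both hydroxyls (Ac2O, pyridine, DMAP cat.) should give 2-acetoxy-3-[(R)-2-acetoxypentadecyl]-5-methoxy-1,4-benzoquinone F7. The quinonyl acetate of F7 is a vinylogous anhydride, so brief treatment with aqueous NaHCO3 in THF at 0 °C should cleave it alone and come back to the route at 21.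

Further compounds
F1 | step 7 | methyl (R)-9-(tert-butyldimethylsilyloxy)-3,5,7-trioxodocosanoate | CCCCCCCCCCCCC[C@H](CC(=O)CC(=O)CC(=O)CC(=O)OC)O[Si](C)(C)C(C)(C)C
F2 | step 7 | methyl 2,4-dihydroxy-6-[(R)-2-(tert-butyldimethylsilyloxy)pentadecyl]benzoate | CCCCCCCCCCCCC[C@H](Cc1cc(O)cc(O)c1C(=O)OC)O[Si](C)(C)C(C)(C)C
F3 | step 7 | methyl 2-hydroxy-4-methoxy-6-[(R)-2-(tert-butyldimethylsilyloxy)pentadecyl]benzoate | CCCCCCCCCCCCC[C@H](Cc1cc(OC)cc(O)c1C(=O)OC)O[Si](C)(C)C(C)(C)C
F4 | step 6 | (R)-3-(tert-butyldimethylsilyloxy)hexadecanal | CCCCCCCCCCCCC[C@H](CC=O)O[Si](C)(C)C(C)(C)C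
F5 | step 6 | 6-[(6R)-6-(tert-butyldimethylsilyloxy)-4-hydroxy-2-oxononadecyl]-2,2-dimethyl-4H-1,3-dioxin-4-one (both C4 epimers) | CCCCCCCCCCCCC[C@H](CC(O)CC(=O)CC1=CC(=O)OC(C)(C)O1)O[Si](C)(C)C(C)(C)C
F6 | step 12 | 2-hydroxy-3-[(R)-2-hydroxypentadecyl]-5-methoxy-1,4-benzoquinone | CCCCCCCCCCCCC[C@H](CC1=C(O)C(=O)C=C(OC)C1=O)O
F7 | step 12 | 2-acetoxy-3-[(R)-2-acetoxypentadecyl]-5-methoxy-1,4-benzoquinone | CCCCCCCCCCCCC[C@H](CC1=C(OC(C)=O)C(=O)C=C(OC)C1=O)OC(C)=O
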